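**Plan**

Numbering: bicycle C1 (bridgehead bearing the cyclohexyl group), C2 and C3 (the CH2–CH2 bridge), C4 (methyl-bearing bridgehead), C5 (CHBr), C6 (CH2), O7; ring A is the carbocycle C1–C6; ring B is the cyclohexyl ring C1' (bonded to C1), C2', C3' (CMe2), C4' (CHBr), C5', C6'.
Enabling feature: O7 sits on the tertiary carbon C4, the bromine sits on the neighbouring C5 anti to O7 (endo), and O7 spans C1 and C4 of ring A; this is the imprint of an anti addition of a C1 hydroxyl and Br+ across a C4=C5 double bond, so the first cut removes O7–C4 together with C5–Br.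
Further cuts: C4=C5 (ring-closing metathesis), C1–C6 (allylation of a ketone), C1–C2 (ketone from an amide), C4'–Br (from an axial alcohol), one C3'–CH3, and ring B through C1'–C2' and C5'–C6' (Diels–Alder).
Forward: ring B first by a catalytic asymmetric Diels–Alder reaction, then its gem-dimethyl ketone and equatorial bromide, then ring A as a cyclohexenol, and last the oxygen bridge, which closes ring O7–C1–C2–C3–C4 and with it the bicycle.
Stereochemistry: C1' from the chiral Diels–Alder catalyst; C4' relayed from C1' (locked-chair reduction, then inversion); C1 from a chiral allylborane, because the two ring domains are too remote for relay; C4 and C5 from C1 in the bromoetherification.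

Key step: step 10

Assumption: the SMILES is read as the (1S,4R,5R) bicycle with the C5 bromine endo (anti to O7), carrying a (1'S,4'S) ring B with trans-1,4 (diequatorial) substituents.

Step 1
Reactants: 1 3-methylbut-3-en-2-one
Product: 2 3-methyl-2-[(triisopropylsilyl)oxy]buta-1,3-diene
Conditions: TIPSOTf, Et3N, CH2Cl2, 0 °C → rt
Reagents that add atoms: triisopropylsilyl trifluoromethanesulfonate, CC(C)[Si](OS(=O)(=O)C(F)(F)F)(C(C)C)C(C)C
Why: Soft enolisation and O-silylation of a methyl ketone whose only enolisable position is the methyl group should give the 2-silyloxydiene; no stereocenter is formed.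

Step 2
Reactants: 2 3-methyl-2-[(triisopropylsilyl)oxy]buta-1,3-diene; 3 2,2,2-trifluoroethyl acrylate
Product: 4 2,2,2-trifluoroethyl (1S)-3-methyl-4-[(triisopropylsilyl)oxy]cyclohex-3-ene-1-carboxylate
Conditions: (R)-3,3-diphenyl-1-(2-methylphenyl)tetrahydro-1H,3H-pyrrolo[1,2-c][1,3,2]oxazaborole·HN(SO2CF3)2 (10 mol %), CH2Cl2, −78 → −40 °C
Reagents that add atoms: none
Why: Catalytic enantioselective Diels–Alder reaction under a cationic chiral oxazaborolidine, in which the diene terminus next to the silyloxy carbon (largest HOMO coefficient) bonds to the acrylate β-carbon, placing the ester 1,4 to OSi and 1,3 to the methyl-bearing carbon, and in which the (R)-catalyst is the antipode expected to shield the Cα Si face of the boron-bound s-trans acrylate so that C1' forms as S.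

Step 3
Reactants: 4 2,2,2-trifluoroethyl (1S)-3-methyl-4-[(triisopropylsilyl)oxy]cyclohex-3-ene-1-carboxylate
Product: 5 (1S)-N-methoxy-N,3-dimethyl-4-[(triisopropylsilyl)oxy]cyclohex-3-ene-1-carboxamide
Conditions: MeNH(OMe)·HCl, i-PrMgCl, THF, −20 °C
Reagents that add atoms: N,O-dimethylhydroxylamine hydrochloride, CNOC.Cl
Why: Magnesium amide aminolysis of the activated ester (Weinreb amide formation) should proceed at low temperature without touching the silyl enol ether or the α-stereocenter, and gives an acyl group that later stops at the ketone stage.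

Step 4
Reactants: 5 (1S)-N-methoxy-N,3-dimethyl-4-[(triisopropylsilyl)oxy]cyclohex-3-ene-1-carboxamide
Product: 6 (1S)-N-methoxy-N,3,3-trimethyl-4-oxocyclohexane-1-carboxamide
Conditions: Bu4N+ Ph3SiF2−, MeI (excess), THF, 0 °C → rt
Reagents that add atoms: iodomethane, CI
Why: Fluoride-promoted regiospecific alkylation of a silyl enol ether, in which desilylation releases the tetrasubstituted enolate only at the position fixed by the cycloaddition and C-methylation creates the quaternary gem-dimethyl carbon C3' beside the new C4' ketone; no stereocenter is formed.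

Step 5
Reactants: 6 (1S)-N-methoxy-N,3,3-trimethyl-4-oxocyclohexane-1-carboxamide
Product: 7 (1S,4R)-4-hydroxy-N-methoxy-N,3,3-trimethylcyclohexane-1-carboxamide
Conditions: LiBH(s-Bu)3 (L-selectride), THF, −78 °C; then H2O
Reagents that add atoms: none
Why: Diastereoselective ketone reduction with a bulky trialkylborohydride, in which the amide is held equatorial (an axial amide would clash 1,3 with the axial C3' methyl) and the hydride enters along the equatorial trajectory, giving the axial C4' alcohol cis to the amide (4'R).

Step 6
Reactants: 7 (1S,4R)-4-hydroxy-N-methoxy-N,3,3-trimethylcyclohexane-1-carboxamide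
Product: 8 (1S,4S)-4-bromo-N-methoxy-N,3,3-trimethylcyclohexane-1-carboxamide
Conditions: PPh3, CBr4, CH2Cl2, 0 °C → reflux
Reagents that add atoms: tetrabromomethane, BrC(Br)(Br)Br
Why: Appel reaction, in which the alkoxyphosphonium ion of the axial alcohol is displaced by bromide in an SN2 step with inversion, so that bromine arrives equatorial and trans to C1' (4'S), while the neutral, non-ionising medium should hold back methyl shift from the neighbouring quaternary carbon.

Step 7
Reactants: 8 (1S,4S)-4-bromo-N-methoxy-N,3,3-trimethylcyclohexane-1-carboxamide; 9 4-bromo-2-methylbut-1-ene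
Product: 11 1-[(1S,4S)-4-bromo-3,3-dimethylcyclohexyl]-4-methylpent-4-en-1-one, via (3-methylbut-3-en-1-yl)magnesium bromide 10 (not isolated)
Conditions: 9, Mg, THF, rt; then 8, THF, −20 → 0 °C; aq. NH4Cl
Reagents that add atoms: none
Why: Weinreb ketone synthesis, in which the Grignard reagent adds only once because the magnesium chelate of the tetrahedral adduct survives until work-up, and in which the hindered secondary bromide and the α-stereocenter should be inert at 0 °C or below; no stereocenter is formed.

Step 8
Reactants: 11 1-[(1S,4S)-4-bromo-3,3-dimethylcyclohexyl]-4-methylpent-4-en-1-one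
Product: 12 (4S)-4-[(1S,4S)-4-bromo-3,3-dimethylcyclohexyl]-7-methylocta-1,7-dien-4-ol
Conditions: B-allyl-10-phenyl-9-borabicyclo[3.3.2]decane (single enantiomer, the antipode that transfers allyl to the Si face), Et2O, −78 → 0 °C; aq. NaOH work-up
Reagents that add atoms: B-allyl-10-phenyl-9-borabicyclo[3.3.2]decane, C=CCB1C2CCCC(CCC2)C1c1ccccc1
Why: Reagent-controlled asymmetric allylboration of a ketone through a closed six-membered chair transition state, in which the rigid chiral boracycle distinguishes the branched cyclohexyl group from the unbranched chain and delivers allyl to the Si face of the carbonyl (O > cyclohexyl C > CH2), setting the tertiary carbinol carbon (later C1) as S.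

Step 9
Reactants: 12 (4S)-4-[(1S,4S)-4-bromo-3,3-dimethylcyclohexyl]-7-methylocta-1,7-dien-4-ol
Product: 13 (1S)-1-[(1S,4S)-4-bromo-3,3-dimethylcyclohexyl]-4-methylcyclohex-3-en-1-ol
Conditions: second-generation Grubbs catalyst (H2IMes)(PCy3)Cl2Ru=CHPh (5 mol %), CH2Cl2, 40 °C
Reagents that add atoms: none
Why: Ring-closing olefin metathesis of the monosubstituted and the 1,1-disubstituted alkene should close ring A with a trisubstituted C4=C5 bond and release ethylene, with the free tertiary alcohol and the alkyl bromide tolerated and the carbinol configuration untouched.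

Step 10
Reactants: 13 (1S)-1-[(1S,4S)-4-bromo-3,3-dimethylcyclohexyl]-4-methylcyclohex-3-en-1-ol
Product: 14 (1S,4R,5R)-5-bromo-1-[(1S,4S)-4-bromo-3,3-dimethylcyclohexyl]-4-methyl-7-oxabicyclo[2.2.1]heptane (the target; numbering of the plan)
Conditions: NBS, CH2Cl2, 0 °C, dark
Reagents that add atoms: N-bromosuccinimide, O=C1CCC(=O)N1Br
Why: Electrophilic bromine adds reversibly to both faces of the C4=C5 bond, but only the bromonium ion anti to the pseudoaxial C1 hydroxyl can be opened from inside, the oxygen attacking the tertiary carbon C4 across ring A through a boat-like conformer. The closest known reaction type is the transannular haloetherification of 1-substituted 4-methylcyclohex-3-en-1-ols to 2-halo-7-oxabicyclo[2.2.1]heptanes (bromo-1,4-cineole type). The single new O7–C4 bond closes ring O7–C1–C2–C3–C4 in the 5-exo mode (C5 stays outside this ring) and at the same time ring O7–C1–C6–C5–C4 in the 5-endo mode, which completes the bridged bicycle. C4 is fixed because O7 can only arrive from the face that carries the C1 hydroxyl (C1 set in step 8), and C5 is fixed by the anti opening of the bromonium ion, which places bromine endo, anti to O7, a position that substitution or radical bromination on a finished bicycle would not be expected to reach. The step needs regioselectivity for C4 over C5, secured by the tertiary (Markovnikov) character of C4 and by the fact that attack at C5 would give an oxetane, and it needs a pseudoaxial hydroxyl, secured by the large cyclohexyl group on C1 taking the pseudoequatorial place. The C4' bromide and the rest of ring B should be inert to N-bromosuccinimide.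

**Compound list**

1 | 3-methylbut-3-en-2-one | CC(=O)C(C)=C | starting material
2 | 3-methyl-2-[(triisopropylsilyl)oxy]buta-1,3-diene | C=C(C)C(=C)O[Si](C(C)C)(C(C)C)C(C)C | intermediate
3 | 2,2,2-trifluoroethyl acrylate | C=CC(=O)OCC(F)(F)F | starting material
4 | 2,2,2-trifluoroethyl (1S)-3-methyl-4-[(triisopropylsilyl)oxy]cyclohex-3-ene-1-carboxylate | CC1=C(O[Si](C(C)C)(C(C)C)C(C)C)CC[C@H](C(=O)OCC(F)(F)F)C1 | intermediate
5 | (1S)-N-methoxy-N,3-dimethyl-4-[(triisopropylsilyl)oxy]cyclohex-3-ene-1-carboxamide | CC1=C(O[Si](C(C)C)(C(C)C)C(C)C)CC[C@H](C(=O)N(C)OC)C1 | intermediate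
6 | (1S)-N-methoxy-N,3,3-trimethyl-4-oxocyclohexane-1-carboxamide | CC1(C)C[C@@H](C(=O)N(C)OC)CCC1=O | intermediate
7 | (1S,4R)-4-hydroxy-N-methoxy-N,3,3-trimethylcyclohexane-1-carboxamide (cis, hydroxyl axial) | CC1(C)C[C@@H](C(=O)N(C)OC)CC[C@H]1O | intermediate
8 | (1S,4S)-4-bromo-N-methoxy-N,3,3-trimethylcyclohexane-1-carboxamide (trans, bromine equatorial) | CC1(C)C[C@@H](C(=O)N(C)OC)CC[C@@H]1Br | intermediate
9 | 4-bromo-2-methylbut-1-ene | C=C(C)CCBr | starting material
10 | (3-methylbut-3-en-1-yl)magnesium bromide | C=C(C)CC[Mg]Br | intermediate (not isolated)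
11 | 1-[(1S,4S)-4-bromo-3,3-dimethylcyclohexyl]-4-methylpent-4-en-1-one | CC1(C)C[C@@H](C(=O)CCC(C)=C)CC[C@@H]1Br | intermediate
12 | (4S)-4-[(1S,4S)-4-bromo-3,3-dimethylcyclohexyl]-7-methylocta-1,7-dien-4-ol | CC1(C)C[C@@H]([C@@](O)(CC=C)CCC(C)=C)CC[C@@H]1Br | intermediate
13 | (1S)-1-[(1S,4S)-4-bromo-3,3-dimethylcyclohexyl]-4-methylcyclohex-3-en-1-ol | CC1(C)C[C@@H]([C@]2(O)CCC(C)=CC2)CC[C@@H]1Br | intermediate
14 | (1S,4R,5R)-5-bromo-1-[(1S,4S)-4-bromo-3,3-dimethylcyclohexyl]-4-methyl-7-oxabicyclo[2.2.1]heptane, by lowest locants (1R,2R,4S)-2-bromo-4-[(1S,4S)-4-bromo-3,3-dimethylcyclohexyl]-1-methyl-7-oxabicyclo[2.2.1]heptane | CC1(C)C[C@@H]([C@@]23CC[C@@](C)(O2)[C@H](Br)C3)CC[C@@H]1Br | target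

**Totals and risks**

Total step count: 10. Longest linear sequence: 10 steps (1 to 14).

Steps most likely to fail:

Step 8. The allylboration may show poor facial discrimination, because the two ketone substituents differ only as branched versus unbranched alkyl, and addition to the hindered ketone may be slow. The fallback gives up induction at this carbon and relies on ring B already being enantiopure. It sets out from 11: addition of allylmagnesium bromide with CeCl3 (THF, −78 °C) without stereocontrol should give 12 together with its carbinol epimer (4R)-4-[(1S,4S)-4-bromo-3,3-dimethylcyclohexyl]-7-methylocta-1,7-dien-4-ol F1. Ring-closing metathesis of the mixture under the conditions of step 9 should give 13 and (1R)-1-[(1S,4S)-4-bromo-3,3-dimethylcyclohexyl]-4-methylcyclohex-3-en-1-ol F2, which are diastereomers and are separated by preparative chromatography. The route is rejoined at 13.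

Step 6. Elimination to the cyclohexene and 1,2-methyl shift may compete with SN2 displacement at a carbon flanked by a quaternary centre. The fallback uses the cis relationship of hydroxyl and acyl group to change the leaving group. It sets out from 7: acid-catalysed lactonisation (camphorsulfonic acid, toluene, reflux) should give the bridged lactone (1R,4S)-6,6-dimethyl-2-oxabicyclo[2.2.2]octan-3-one F3. Opening of its alkyl C–O bond by bromide (Me3SiBr, CH2Cl2, 40 °C; then H2O) should give, with inversion, (1S,4S)-4-bromo-3,3-dimethylcyclohexane-1-carboxylic acid F4. Amide coupling with N,O-dimethylhydroxylamine (carbodiimide activation) comes back to the route at 8.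

Step 4. Protodesilylation without alkylation, or O-methylation, may occur at the hindered tetrasubstituted enolate. The fallback replaces alkylation by cyclopropanation and ring opening. It sets out from 5: Et2Zn and CH2I2 (CH2Cl2, 0 °C) should give the siloxycyclopropane (3S)-N-methoxy-N,1-dimethyl-6-[(triisopropylsilyl)oxy]bicyclo[4.1.0]heptane-3-carboxamide F5 as a mixture of ring-fusion diastereomers that converge. Desilylation with Bu4NF followed by base-induced opening of the cyclopropanol at the C(O)–CH2 bond (KOH, MeOH) should give the gem-dimethyl ketone and come back to the route at 6.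

Further compounds
F1 | step 8 | (4R)-4-[(1S,4S)-4-bromo-3,3-dimethylcyclohexyl]-7-methylocta-1,7-dien-4-ol | CC1(C)C[C@@H]([C@](O)(CC=C)CCC(C)=C)CC[C@@H]1Br
F2 | step 8 | (1R)-1-[(1S,4S)-4-bromo-3,3-dimethylcyclohexyl]-4-methylcyclohex-3-en-1-ol | CC1(C)C[C@@H]([C@@]2(O)CCC(C)=CC2)CC[C@@H]1Br
F3 | step 6 | (1R,4S)-6,6-dimethyl-2-oxabicyclo[2.2.2]octan-3-one | CC1(C)C[C@@H]2CC[C@H]1OC2=O
F4 | step 6 | (1S,4S)-4-bromo-3,3-dimethylcyclohexane-1-carboxylic acid | CC1(C)C[C@@H](C(=O)O)CC[C@@H]1Br
F5 | step 4 | (3S)-N-methoxy-N,1-dimethyl-6-[(triisopropylsilyl)oxy]bicyclo[4.1.0]heptane-3-carboxamide | CC12CC1(O[Si](C(C)C)(C(C)C)C(C)C)CC[C@H](C(=O)N(C)OC)C2
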